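Numbering: ring C1–C10, lactone carbons C11 (α), C12 (C=O) and C13 (=CH2), C14 the methyl on C10, C15 the methylene on C4.

**Plan**
- Retrosynthesis first removes the C1/C10 epoxide oxygen, opens the C12–O6 lactone (C12 back to a protected carbinol) and the C8 angelate, and then cuts C7–C8.
- That cut is possible because the ring bond C7–C8 lies in a homoallylic alcohol unit: hydroxyl on C8, and on C7 the carbon C11 with its exocyclic C13 methylene. This is what a [2,3]-Wittig shift of a C8–O–C13 allylic ether leaves behind, so the ten-membered ring goes back to a thirteen-membered cyclic ether with SnBu3 on C8.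
- The ether ring is opened at O–C13 (Williamson), the C11=C7 olefin by a Horner–Wadsworth–Emmons reaction, and the chain at C3–C4 (B-alkyl Suzuki coupling).
- Forward: a diene alcohol (C1–C3, C8–C10) from anhydromevalonolactone and an enol triflate (C4–C7, C15) from D-erythronolactone acetonide are coupled; C7 is extended, C13 becomes a chloride and C8 an α-hydroxystannane. The thirteen-membered ether closes first, the ten-membered carbocycle second (ring contraction), the lactone third, the epoxide last.
- Stereochemistry: C5/C6 from the chiral pool; Z C1=C10 from the ring of the starting lactone; E C11=C7 from the olefination; C8 from reagent-controlled reduction of the acylstannane and inversion in the shift; C7 from the olefin geometry and the acetonide; C1/C10 from face-selective epoxidation.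

Key step: step 19

Assumption: (R)-BINAL-H is taken to give the (8S)-α-hydroxystannane, as with simple acylstannanes (the enantiomeric reagent is used if the sense is opposite), and the peracid is taken to add to the outer face of C1=C10 that gives the (1R,10S)-epoxide.

Step 1
Reactants: 1 4-methyl-5,6-dihydro-2H-pyran-2-one
Product: 2 4-methyl-5,6-dihydro-2H-pyran-2-ol (lactol)
Conditions: i-Bu2AlH (1.1 equiv), CH2Cl2, −78 °C; aq. KNaC4H4O6
Reagents that add atoms: none
Why: Partial reduction of a lactone: at −78 °C the aluminium lactolate is stable, so reduction stops at the lactol, and the ring keeps C2 and C9 cis on the future C1=C10 olefin.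

Step 2
Reactants: 2 lactol
Product: 3 (3Z)-3-methylhexa-3,5-dien-1-ol
Conditions: Ph3PCH3Br, KN(SiMe3)2, THF, 0 °C; then 2, 0 °C → rt
Reagents that add atoms: methyltriphenylphosphonium bromide, C[P+](c1ccccc1)(c1ccccc1)c1ccccc1.[Br-]
Why: Wittig methylenation of the ring-opened hydroxy enal form of the lactol adds C3 and carries over the Z geometry that the ring had fixed.

Step 3
Reactants: 3 dienol
Product: 4 TBS ether of 3
Conditions: TBSCl, imidazole, CH2Cl2, 0 °C → rt
Reagents that add atoms: tert-butyldimethylsilyl chloride, CC(C)(C)[Si](C)(C)Cl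
Why: Standard silylation of a primary alcohol; the TBS ether survives hydroboration, cross-coupling, hydride reduction and mild acid.

Step 4
Reactants: 5 2,3-O-isopropylidene-D-erythronolactone
Product: 6 hydroxy N-methoxy-N-methylamide
Conditions: MeNH(OMe)·HCl, AlMe3, CH2Cl2, 0 °C → rt
Reagents that add atoms: N,O-dimethylhydroxylamine hydrochloride, CNOC.Cl
Why: Aminolysis of a lactone by an aluminium amide opens the ring to the N-methoxy-N-methylamide without touching C5 and C6, which come unchanged from the chiral pool.

Step 5
Reactants: 6 hydroxy amide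
Product: 7 TES ether of 6
Conditions: TESCl, imidazole, CH2Cl2, 0 °C
Reagents that add atoms: chlorotriethylsilane, CC[Si](Cl)(CC)CC
Why: Immediate silylation of the primary alcohol prevents relactonisation, and TES is chosen because it can later be removed beside a TBS ether.

Step 6
Reactants: 7 silylated amide
Product: 8 methyl ketone
Conditions: MeMgBr, THF, −20 → 0 °C
Reagents that add atoms: methylmagnesium bromide, C[Mg]Br
Why: Grignard addition to an N-methoxy-N-methylamide stops at the chelated tetrahedral intermediate and gives the ketone on work-up; the new methyl carbon becomes C15.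

Step 7
Reactants: 8 methyl ketone
Product: 9 enol triflate
Conditions: KN(SiMe3)2, THF, −78 °C; PhNTf2, −78 → 0 °C
Reagents that add atoms: N-phenylbis(trifluoromethanesulfonimide), O=S(=O)(N(c1ccccc1)S(=O)(=O)C(F)(F)F)C(F)(F)F
Why: Kinetic deprotonation of the methyl group and O-triflation of the enolate give the 1,1-disubstituted enol triflate, while the hindered α-alkoxy methine is left alone so C5 is not epimerised.

Step 8
Reactants: 4 silylated diene; 9 enol triflate
Product: 11 bis-silyl triene, via B-alkyl-9-BBN adduct 10 (not isolated)
Conditions: 4, 9-BBN, THF, rt; then 9, Pd(dppf)Cl2 (5 mol %), AsPh3, aq. K3PO4, DMF, rt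
Reagents that add atoms: none
Why: 9-BBN adds to the terminal vinyl group of the diene with boron on C3, and B-alkyl Suzuki coupling with the enol triflate forms C3–C4 and installs the C4=C15 methylene directly.

Step 9
Reactants: 11 bis-silyl triene
Product: 12 C7 alcohol
Conditions: PPTS (0.1 equiv), MeOH, 0 °C
Reagents that add atoms: none
Why: Selective solvolysis of silyl ethers: a primary TES ether is cleaved much faster than the primary TBS ether or the internal acetonide.

Step 10
Reactants: 12 C7 alcohol
Product: 13 C7 aldehyde
Conditions: DMP, NaHCO3, CH2Cl2, 0 °C → rt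
Reagents that add atoms: none
Why: Buffered periodinane oxidation gives the α-alkoxy aldehyde without base, so the cis-dioxolane centre C6 is not epimerised; the aldehyde is used at once.

Step 11
Reactants: 13 C7 aldehyde; 14 ethyl 2-(diethoxyphosphoryl)acrylate; 15 4-methoxybenzyl alcohol
Product: 17 (7E)-enoate, via sodium phosphonate carbanion 16 (not isolated)
Conditions: 15, NaH, THF, 0 °C; 14, 0 °C; then 13, −78 → 0 °C
Reagents that add atoms: none
Why: Conjugate addition of the alkoxide to the phosphonoacrylate gives carbanion 16, and its Horner–Wadsworth–Emmons reaction should give the trisubstituted enoate with the ester trans to C6, as usual for α-branched phosphonoacetates; any Z isomer is removed by chromatography and the geometry checked by NOE.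

Step 12
Reactants: 17 enoate
Product: 18 C13 allylic alcohol
Conditions: i-Bu2AlH (2.5 equiv), CH2Cl2, −78 °C
Reagents that add atoms: none
Why: 1,2-Reduction of the enoate gives the allylic alcohol with the olefin geometry intact (C13 trans to C6, C12 cis to C6).

Step 13
Reactants: 18 allylic alcohol
Product: 20 C13 allylic chloride, via allylic mesylate 19 (not isolated)
Conditions: MsCl, 2,4,6-collidine, LiCl, DMF, 0 °C
Reagents that add atoms: lithium chloride, [Li+].[Cl-]
Why: Mesylation and in situ SN2 displacement by chloride convert the primary allylic alcohol into the chloride without allylic transposition or loss of geometry.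

Step 14
Reactants: 20 allylic chloride
Product: 21 C8 alcohol
Conditions: HF·pyridine, pyridine, THF, 0 °C → rt
Reagents that add atoms: none
Why: Buffered HF·pyridine cleaves the primary TBS ether, while the allylic chloride, acetonide and PMB ether are inert to it.

Step 15
Reactants: 21 C8 alcohol
Product: 22 chloro aldehyde
Conditions: DMP, NaHCO3, CH2Cl2, 0 °C
Reagents that add atoms: none
Why: Buffered periodinane oxidation gives the β,γ-unsaturated aldehyde without acid or base that would move the olefin into conjugation; it is used directly.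

Step 16
Reactants: 22 chloro aldehyde
Product: 24 acylstannane, via lithium stannyl alkoxide 23 (not isolated)
Conditions: Bu3SnH, LiN(i-Pr)2, THF, 0 °C; then 22, −78 °C; then 1,1′-(azodicarbonyl)dipiperidine (ADD), −78 → 0 °C
Reagents that add atoms: tributyltin hydride, CCCC[SnH](CCCC)CCCC
Why: Bu3SnLi adds to an aldehyde within minutes at −78 °C, faster than it substitutes the allylic chloride when one equivalent is used, and the alkoxide 23 is oxidised in the same flask by hydride transfer to the azo compound, the established route from aldehydes to acylstannanes.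

Step 17
Reactants: 24 acylstannane
Product: 25 (8S)-α-hydroxystannane
Conditions: (R)-BINAL-H, LiAlH(OEt)[(R)-1,1′-binaphthalene-2,2′-diolate] (3 equiv), THF, −78 °C
Reagents that add atoms: none
Why: Enantioselective reduction of acylstannanes by BINAL-H is reagent-controlled and should set C8 as S; the chloride is inert to the hydride at −78 °C, and the labile product is carried on immediately.

Step 18
Reactants: 25 α-hydroxystannane
Product: 26 thirteen-membered stannyl ether
Conditions: EtMgBr (1.05 equiv), THF, 0 °C; HMPA, Bu4NI (cat.), 0.004 M, rt → 45 °C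
Reagents that add atoms: none
Why: Williamson macro-etherification: the bromomagnesium alkoxide displaces the primary allylic chloride at C13 (13-exo-tet) under high dilution, as in known closures of thirteen-membered allylic ethers, with retention at C8 because only the O–H bond is involved.

Step 19
Reactants: 26 thirteen-membered stannyl ether
Product: 28 cyclodecenol, via α-alkoxy organolithium 27 (not isolated)
Conditions: n-BuLi (1.2 equiv), THF, −78 °C; then aq. NH4Cl
Reagents that add atoms: none
Why: Proposed new method: n-BuLi exchanges tin for lithium at −78 °C with retention to give the configurationally stable α-alkoxy organolithium 27, whose carbanion attacks C7 of the C11=C7 olefin through a five-membered envelope (C8, O, C13, C11, C7) while O–C13 breaks, a suprafacial [2,3]-Wittig shift that inverts C8. The closest known reactions are the [2,3]-Wittig ring contractions of thirteen-membered allylic and propargylic ethers to cyclodecenols (there with stabilised carbanions made by deprotonation) and the open-chain Still–Wittig rearrangement of enantioenriched α-alkoxystannanes; a non-stabilised, tin-derived secondary carbanion in a ring contraction has not been shown. The ten-membered carbocycle closes by transannular C7–C8 bond formation, so the thirteen-membered ether contracts by three atoms and no high dilution is needed. C8 follows from the (8S)-stannane by retentive exchange and invertive shift, and C7 follows relative to C8 from the E geometry of C11=C7 (C6 trans to C13), which together with the C12 branch on C11 keeps C9 exo on the envelope and gives the 7,8-anti product. The step needs the carbanion to reach the face of C7 that is syn to O6 when H6 eclipses the olefin (the rotamer enforced by allylic strain with the C12 methylene); the cis-fused acetonide keeps the torsion C4–C5–C6–C7 small and so holds C4 over the other face, leaving the required one open. Chemoselectivity rests on tin–lithium exchange being much faster at −78 °C than deprotonation next to the ether oxygens or at the PMB group, and on the [2,3] path out-running the [1,2] shift at that temperature.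

Step 20
Reactants: 28 cyclodecenol; 29 angelic acid
Product: 30 C8 angelate
Conditions: 29, 2,4,6-trichlorobenzoyl chloride, NEt3, toluene, rt; then 28, 80 °C
Reagents that add atoms: none
Why: Yamaguchi-type esterification through the mixed anhydride, run without DMAP, acylates the secondary alcohol while keeping the Z geometry of the angelate.

Step 21
Reactants: 30 angelate
Product: 31 C12 allylic alcohol
Conditions: DDQ, CH2Cl2/pH 7 buffer, 0 °C
Reagents that add atoms: none
Why: Oxidative cleavage of the PMB ether by DDQ and water releases the primary alcohol without affecting the acetonide, the ester or the olefins.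

Step 22
Reactants: 31 allylic alcohol
Product: 32 C12 enal
Conditions: MnO2, CH2Cl2, rt
Reagents that add atoms: none
Why: MnO2 oxidises the allylic alcohol selectively to the 2-substituted acrolein.

Step 23
Reactants: 32 enal
Product: 33 C12 acrylic acid
Conditions: NaClO2, NaH2PO4, 2-methyl-2-butene, t-BuOH/H2O, 0 °C → rt
Reagents that add atoms: sodium chlorite, [Na+].[O-]Cl=O
Why: Pinnick oxidation with an alkene as hypochlorite scavenger converts the enal into the acid without touching the other olefins.

Step 24
Reactants: 33 acetonide acid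
Product: 35 hydroxy α-methylene lactone, via dihydroxy acid 34 (not isolated)
Conditions: TsOH·H2O (0.2 equiv), THF/H2O (10:1), 40 °C
Reagents that add atoms: none
Why: Acid hydrolysis of the acetonide frees the 5,6-diol, and the acid closes onto O6 (5-exo-trig) to the five-membered lactone, favoured over the six-membered lactone onto O5; C5–OH stays free and the cis ring fusion follows from the configurations already set at C6 and C7.

Step 25
Reactants: 35 hydroxy lactone
Product: 36 target CNP0227074.3
Conditions: mCPBA (1.05 equiv), NaHCO3, CH2Cl2, −20 → 0 °C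
Reagents that add atoms: 3-chloroperoxybenzoic acid, O=C(OO)c1cccc(Cl)c1
Why: The peracid epoxidises the most electron-rich olefin, the trisubstituted C1=C10, ahead of the 1,1-disubstituted C4=C15 and the two conjugated olefins, with retention of the cis geometry; oxygen is expected to add from the outer face of the olefin in the cis-fused ring, assumed to give the (1R,10S)-epoxide.

**Compound list**

1 | 4-methyl-5,6-dihydro-2H-pyran-2-one (anhydromevalonolactone) | CC1=CC(=O)OCC1 | starting material
2 | 4-methyl-5,6-dihydro-2H-pyran-2-ol (lactol, anomeric mixture) | CC1=CC(O)OCC1 | intermediate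
3 | (3Z)-3-methylhexa-3,5-dien-1-ol | C=C/C=C(/C)CCO | intermediate
4 | tert-butyldimethylsilyl ether of 3 | C=C/C=C(/C)CCO[Si](C)(C)C(C)(C)C | intermediate
5 | 2,3-O-isopropylidene-D-erythronolactone, (3aR,6aR) | O=C1[C@@H]2OC(C)(C)O[C@@H]2CO1 | starting material
6 | (4R,5R)-5-(hydroxymethyl)-N-methoxy-N,2,2-trimethyl-1,3-dioxolane-4-carboxamide | CON(C)C(=O)[C@@H]1OC(C)(C)O[C@@H]1CO | intermediate
7 | triethylsilyl ether of 6, (4R,5R) | CON(C)C(=O)[C@@H]1OC(C)(C)O[C@@H]1CO[Si](CC)(CC)CC | intermediate
8 | 1-[(4R,5R)-2,2-dimethyl-5-(triethylsilyloxymethyl)-1,3-dioxolan-4-yl]ethanone | CC(=O)[C@@H]1OC(C)(C)O[C@@H]1CO[Si](CC)(CC)CC | intermediate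
9 | 1-[(4R,5R)-2,2-dimethyl-5-(triethylsilyloxymethyl)-1,3-dioxolan-4-yl]vinyl trifluoromethanesulfonate | C=C(OS(=O)(=O)C(F)(F)F)[C@@H]1OC(C)(C)O[C@@H]1CO[Si](CC)(CC)CC | intermediate
10 | B-[(3Z)-6-(tert-butyldimethylsilyloxy)-4-methylhex-3-enyl]-9-borabicyclo[3.3.1]nonane | CC(C)(C)[Si](C)(C)OCC/C(C)=C\CCB1C2CCCC1CCC2 | intermediate (not isolated)
11 | bis-silyl triene: chain C7 to C8 with O7-TES, O5/O6 acetonide, C4=C15 methylene, O8-TBS; (1(10)Z,5S,6R) | CC(C)(C)[Si](C)(C)OCC/C(C)=C\CCC(=C)[C@@H]1OC(C)(C)O[C@@H]1CO[Si](CC)(CC)CC | intermediate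
12 | C7 alcohol of 11 (O7 free); (1(10)Z,5S,6R) | CC(C)(C)[Si](C)(C)OCC/C(C)=C\CCC(=C)[C@@H]1OC(C)(C)O[C@@H]1CO | intermediate
13 | C7 aldehyde; (1(10)Z,5S,6S), the descriptor at C6 changes with the formyl group, the arrangement does not | CC(C)(C)[Si](C)(C)OCC/C(C)=C\CCC(=C)[C@@H]1OC(C)(C)O[C@@H]1C=O | intermediate
14 | ethyl 2-(diethoxyphosphoryl)acrylate | C=C(C(=O)OCC)P(=O)(OCC)OCC | starting material
15 | 4-methoxybenzyl alcohol | COc1ccc(CO)cc1 | starting material
16 | sodium salt of ethyl 2-(diethoxyphosphoryl)-3-(4-methoxybenzyloxy)propanoate (carbanion) | [Na+].CCOC(=O)[C-](COCc1ccc(OC)cc1)P(=O)(OCC)OCC | intermediate (not isolated)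
17 | ethyl enoate: C11 carries CO2Et (C13, trans to C6) and CH2OPMB (C12, cis to C6); (1(10)Z,5S,6R,7E) | CC(C)(C)[Si](C)(C)OCC/C(C)=C\CCC(=C)[C@@H]1OC(C)(C)O[C@@H]1/C=C(/C(=O)OCC)COCc2ccc(OC)cc2 | intermediate
18 | C13 allylic alcohol (C13H2OH trans to C6); (1(10)Z,5S,6R) | CC(C)(C)[Si](C)(C)OCC/C(C)=C\CCC(=C)[C@@H]1OC(C)(C)O[C@@H]1/C=C(/CO)COCc2ccc(OC)cc2 | intermediate
19 | C13 allylic mesylate of 18 | CC(C)(C)[Si](C)(C)OCC/C(C)=C\CCC(=C)[C@@H]1OC(C)(C)O[C@@H]1/C=C(/COS(C)(=O)=O)COCc2ccc(OC)cc2 | intermediate (not isolated)
20 | C13 allylic chloride (C13 trans to C6), O8-TBS; (1(10)Z,5S,6R,7E) | CC(C)(C)[Si](C)(C)OCC/C(C)=C\CCC(=C)[C@@H]1OC(C)(C)O[C@@H]1/C=C(/CCl)COCc2ccc(OC)cc2 | intermediate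
21 | C8 alcohol of 20 | OCC/C(C)=C\CCC(=C)[C@@H]1OC(C)(C)O[C@@H]1/C=C(/CCl)COCc2ccc(OC)cc2 | intermediate
22 | chloro aldehyde (C8 formyl, C13 chloride); (1(10)Z,5S,6R,7E) | O=CC/C(C)=C\CCC(=C)[C@@H]1OC(C)(C)O[C@@H]1/C=C(/CCl)COCc2ccc(OC)cc2 | intermediate
23 | lithium alkoxide of the C8 tributylstannyl carbinol (both C8 epimers) | [Li+].CCCC[Sn](CCCC)(CCCC)C([O-])C/C(C)=C\CCC(=C)[C@@H]1OC(C)(C)O[C@@H]1/C=C(/CCl)COCc2ccc(OC)cc2 | intermediate (not isolated)
24 | C8 acyl(tributyl)stannane | CCCC[Sn](CCCC)(CCCC)C(=O)C/C(C)=C\CCC(=C)[C@@H]1OC(C)(C)O[C@@H]1/C=C(/CCl)COCc2ccc(OC)cc2 | intermediate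
25 | (8S)-α-hydroxystannane with C13 chloride; (1(10)Z,5S,6R,7E,8S) | CCCC[Sn](CCCC)(CCCC)[C@H](O)C/C(C)=C\CCC(=C)[C@@H]1OC(C)(C)O[C@@H]1/C=C(/CCl)COCc2ccc(OC)cc2 | intermediate
26 | thirteen-membered ether C8–O–C13 with SnBu3 on C8, C12H2OPMB on C11, acetonide on O5/O6; (1(10)Z,5S,6R,7E,8S) | CCCC[Sn](CCCC)(CCCC)[C@@H]1OC/C(COCc2ccc(OC)cc2)=C/[C@H]3OC(C)(C)O[C@H]3C(=C)CC/C=C(C)\C1 | intermediate
27 | C8-lithio analogue of 26 (tin replaced by lithium with retention) | [Li][C@@H]1OC/C(COCc2ccc(OC)cc2)=C/[C@H]3OC(C)(C)O[C@H]3C(=C)CC/C=C(C)\C1 | intermediate (not isolated)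
28 | cyclodecenol: ten-membered ring, C8–OH, C7 bearing C11(=C13H2)CH2OPMB, acetonide on O5/O6; (1(10)Z,5S,6R,7R,8S) | C=C(COCc2ccc(OC)cc2)[C@@H]1[C@@H](O)C/C(C)=C\CCC(=C)[C@@H]3OC(C)(C)O[C@H]13 | intermediate
29 | angelic acid, (Z)-2-methylbut-2-enoic acid | C/C=C(/C)C(=O)O | starting material
30 | C8 angelate of 28 | C=C(COCc2ccc(OC)cc2)[C@@H]1[C@@H](OC(=O)/C(C)=C\C)C/C(C)=C\CCC(=C)[C@@H]3OC(C)(C)O[C@H]13 | intermediate
31 | C12 allylic alcohol (PMB removed) | C=C(CO)[C@@H]1[C@@H](OC(=O)/C(C)=C\C)C/C(C)=C\CCC(=C)[C@@H]3OC(C)(C)O[C@H]13 | intermediate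
32 | C12 enal | C=C(C=O)[C@@H]1[C@@H](OC(=O)/C(C)=C\C)C/C(C)=C\CCC(=C)[C@@H]3OC(C)(C)O[C@H]13 | intermediate
33 | C12 acrylic acid, acetonide intact | C=C(C(=O)O)[C@@H]1[C@@H](OC(=O)/C(C)=C\C)C/C(C)=C\CCC(=C)[C@@H]3OC(C)(C)O[C@H]13 | intermediate
34 | 5,6-dihydroxy acid | C=C(C(=O)O)[C@@H]1[C@@H](OC(=O)/C(C)=C\C)C/C(C)=C\CCC(=C)[C@H](O)[C@@H]1O | intermediate (not isolated)
35 | 1,10-deoxy target: cis-fused 6,12-olide, 5-OH, 8-angelate; (1(10)Z,5S,6R,7R,8S) | C=C1C(=O)O[C@@H]2[C@H]1[C@@H](OC(=O)/C(C)=C\C)C/C(C)=C\CCC(=C)[C@@H]2O | intermediate
36 | CNP0227074.3; (1R,5S,6R,7R,8S,10S) | C=C1C(=O)O[C@@H]2[C@H]1[C@@H](OC(=O)/C(C)=C\C)C[C@]1(C)O[C@@H]1CCC(=C)[C@@H]2O | target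

**Step count**

Total: 25 steps. Longest linear sequence: 22 steps (5 to 36, steps 4–25).

**Steps most likely to fail**

Step 19 (new method). The carbanion may add to the wrong face of C7, because an allylic C–O bond prefers to lie anti to an incoming carbanion and that preference points to the other face. The [1,2]-shift may also compete, or the organolithium may be protonated before it rearranges. The fallback uses known chemistry and sets out from chloro aldehyde 22. Chloride is exchanged for iodide (NaI, acetone) to give the iodo aldehyde F1. CrCl2 in THF at high dilution then converts the allylic iodide into an allylchromium species of trivalent chromium, which adds through C7 to the C8 aldehyde by a chair transition state (intramolecular Nozaki–Hiyama allylation). This forms the same C7–C8 bond, the C11=C13 methylene and the C8 hydroxyl, normally with the 7,8-anti relationship, and returns to the route at cyclodecenol 28.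

Step 18. The magnesium alkoxide may fragment back to aldehyde 22 and a stannyl anion, or oligomerise instead of closing the ring. The fallback sets out from hydroxystannane 25 and replaces the alkali-type alkoxide displacement by a metal-catalysed allylic etherification. Et2Zn (0.5 equiv) forms the zinc alkoxide and Pd(PPh3)4 (zerovalent palladium) ionises the allylic chloride to the π-allyl complex. Oxygen then attacks the unsubstituted C13 terminus (Tsuji–Trost etherification, known for zinc alkoxides of aliphatic alcohols). It returns at the thirteen-membered ether 26, with the olefin geometry checked by NOE, and makes no new compound (F0).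

Step 25. Facial selectivity on the Z olefin may be poor or opposite, and the free C5 hydroxyl may direct the peracid to C4=C15. The fallback sets out from 35 and replaces substrate control by reagent control. The dioxirane is generated in situ from the fructose-derived ketone (the enantiomer that matches the required face) and KHSO5 in buffered MeCN/H2O (Shi epoxidation, established for trisubstituted olefins and not hydroxyl-directed). It returns at target 36 and makes no new compound (F0).

Further compounds
F1 | step 19 | iodo aldehyde (C8 formyl, C13 iodide), otherwise as 22 | O=CC/C(C)=C\CCC(=C)[C@@H]1OC(C)(C)O[C@@H]1/C=C(/CI)COCc2ccc(OC)cc2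
F0 | step 18 | none | none
F0 | step 25 | none | none
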